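The lactone carbinol carbon C6 is allylic to the ring C4=C5 double bond and its neighbour C7 carries the acyl carbon C11: the γ-lactone with C4=C5–C6–C7 is the 1,2-carbo-oxygenation pattern of a C4=C5–C6=C7 diene. Everything rests on fusing the α-methylene lactone onto an acyclic (E,E)-diene with 2-bromoacrylic acid under palladium catalysis; one operation forms C11–C7 and O–C6, sets C6 and C7 from the dioxolane stereocentre C8 and keeps the C4=C5 geometry. The diene comes from butynediol, an alkylzinc and glyceraldehyde acetonide. The ten-membered ring is closed afterwards (C9–C10) by a Nozaki–Hiyama–Kishi reaction.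

Key step: step 6

Remark: locants follow germacrane numbering (C6 = lactone CH–O, C7 = CH bonded to C11, C8 = CH–O-isobutyryl, C9 = CH–OAc, C10=C1 = enoate alkene with C14 ester, C4=C5 = alkene with C15H2OH, C11–C13 = α-methylene acyl unit). The CIP label at C7 changes with the C8 substituent although the geometry does not; the target is 6R,7S,8S,9S.

Step 1
Reactants: 1 but-2-yne-1,4-diol
Product: 2 4-[(tert-butyldiphenylsilyl)oxy]but-2-yn-1-ol
Conditions: TBDPSCl (1 equiv), imidazole, diol (4 equiv), DMF/THF, 0 °C to rt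
Reagents that add atoms: tert-butyl(chloro)diphenylsilane, CC(C)(C)[Si](Cl)(c1ccccc1)c1ccccc1
Why: O-silylation of an alcohol, made mono-selective by the excess of the symmetric diol.

Step 2
Reactants: 2 4-[(tert-butyldiphenylsilyl)oxy]but-2-yn-1-ol
Product: 4 (2Z)-4-[(tert-butyldiphenylsilyl)oxy]-3-iodobut-2-en-1-ol, via cyclic alkenylalanate 3 (not isolated)
Conditions: Red-Al, THF, 0 °C to rt; then I2, THF, −78 to 0 °C; Rochelle salt work-up
Reagents that add atoms: Red-Al, [Na+].COCCO[AlH2-]OCCOC (only hydride reaches 4; Al, Na and alkoxide stay in intermediate 3); iodine, II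
Why: Hydroxyl-directed trans-hydroalumination puts hydride next to the free carbinol and aluminium on the distal alkyne carbon in a five-membered alanate, and iodinolysis with retention should give the Z iodide with iodine cis to the CH2OH carbon (future C6).

Step 3
Reactants: 4 (2Z)-4-[(tert-butyldiphenylsilyl)oxy]-3-iodobut-2-en-1-ol; 5 [2-(1,3-dioxolan-2-yl)ethyl]zinc bromide
Product: 6 (2E)-3-{[(tert-butyldiphenylsilyl)oxy]methyl}-5-(1,3-dioxolan-2-yl)pent-2-en-1-ol
Conditions: Pd(dppf)Cl2 (5 mol %), 5 (2.5 equiv), THF, rt to 50 °C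
Reagents that add atoms: none
Why: Negishi sp2–sp3 coupling with retention of alkene geometry places the C3–C1 chain cis to C6, which fixes the C4=C5 geometry of the target (C15 trans to C6).

Step 4
Reactants: 6 (2E)-3-{[(tert-butyldiphenylsilyl)oxy]methyl}-5-(1,3-dioxolan-2-yl)pent-2-en-1-ol
Product: 7 tert-butyl{[(2E)-4-bromo-2-[2-(1,3-dioxolan-2-yl)ethyl]but-2-en-1-yl]oxy}diphenylsilane
Conditions: CBr4, PPh3, 2,6-lutidine, CH2Cl2, 0 °C
Reagents that add atoms: carbon tetrabromide, BrC(Br)(Br)Br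
Why: Appel bromination of a primary allylic alcohol under neutral conditions that the acetal and the silyl ether tolerate.

Step 5
Reactants: 7 tert-butyl{[(2E)-4-bromo-2-[2-(1,3-dioxolan-2-yl)ethyl]but-2-en-1-yl]oxy}diphenylsilane; 8 tributylphosphane; 9 (4R)-2,2-dimethyl-1,3-dioxolane-4-carbaldehyde
Product: 12 (4S)-4-[(1E,3E)-4-{[(tert-butyldiphenylsilyl)oxy]methyl}-6-(1,3-dioxolan-2-yl)hexa-1,3-dien-1-yl]-2,2-dimethyl-1,3-dioxolane, via phosphonium bromide 10 (not isolated), via allylic ylide 11 (not isolated)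
Conditions: 8, MeCN/THF, rt; then KOtBu, THF, −78 °C; then 9, −78 °C to rt
Reagents that add atoms: none
Why: Wittig olefination with an allylic trialkylphosphonium ylide, a reagent class that is E-selective, should form the E C6=C7 bond, while C8 comes unchanged from the chiral pool in 9 (added cold to avoid α-epimerisation).

Step 6
Reactants: 12 (4S)-4-[(1E,3E)-4-{[(tert-butyldiphenylsilyl)oxy]methyl}-6-(1,3-dioxolan-2-yl)hexa-1,3-dien-1-yl]-2,2-dimethyl-1,3-dioxolane; 13 2-bromoprop-2-enoic acid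
Product: 14 (4S,5R)-5-[(1E)-2-{[(tert-butyldiphenylsilyl)oxy]methyl}-4-(1,3-dioxolan-2-yl)but-1-en-1-yl]-4-[(4S)-2,2-dimethyl-1,3-dioxolan-4-yl]-3-methylideneoxolan-2-one
Conditions: Pd(OAc)2 (10 mol %), P(2-furyl)3 (20 mol %), Ag2CO3 (1.2 equiv), MeCN, 60 °C, slow addition of 13 (2 equiv)
Reagents that add atoms: none
Why: Pd(0) inserts into the C–Br bond of 13, the alkenylpalladium carboxylate adds syn across C6=C7 with carbon going to the less substituted diene terminus C7 (C11–C7 bond), and the resulting η3-allylpalladium (C6–C5–C4) is captured at C6 by the palladium-bound carboxylate (O–C6 bond) with release of Pd(0). The closest known reaction type is the Larock heteroannulation of 1,3-dienes by vinylic halides that carry a carboxylic acid. The lactone closes in a 5-exo mode on the allyl terminus C6, since attack at C4 would need a seven-membered ring at a fully substituted carbon. C7 is controlled by the C8 dioxolane stereocentre (insertion on the face anti to the allylic C8–O bond, inside-alkoxy model), and C6 follows from syn insertion and inner-sphere C–O bond formation on the palladium face, a net syn addition to the E alkene that should give the trans 6R,7S lactone. The C4=C5 geometry should be kept because the fully substituted allyl terminus C4 resists η3–η1–η3 isomerisation. The step needs terminus regioselectivity and chemoselectivity for the diene, secured by the mono- versus disubstituted diene ends and by the absence of any other reactive alkene or halide in 12, while halide abstraction by silver keeps the carboxylate on palladium.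

Step 7
Reactants: 14 (4S,5R)-5-[(1E)-2-{[(tert-butyldiphenylsilyl)oxy]methyl}-4-(1,3-dioxolan-2-yl)but-1-en-1-yl]-4-[(4S)-2,2-dimethyl-1,3-dioxolan-4-yl]-3-methylideneoxolan-2-one
Product: 15 (4E)-4-{[(tert-butyldiphenylsilyl)oxy]methyl}-5-{(2R,3R)-3-[(1S)-1,2-dihydroxyethyl]-4-methylidene-5-oxooxolan-2-yl}pent-4-enal
Conditions: AcOH/H2O (4:1), 45 °C
Reagents that add atoms: water, O
Why: Acid-catalysed acetal hydrolysis removes the isopropylidene ketal and the ethylene acetal together, while the TBDPS ether and the allylic lactone should tolerate aqueous acetic acid.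

Step 8
Reactants: 15 (4E)-4-{[(tert-butyldiphenylsilyl)oxy]methyl}-5-{(2R,3R)-3-[(1S)-1,2-dihydroxyethyl]-4-methylidene-5-oxooxolan-2-yl}pent-4-enal; 16 methyl (triphenyl-λ5-phosphanylidene)acetate
Product: 17 methyl (2Z,6E)-6-{[(tert-butyldiphenylsilyl)oxy]methyl}-7-{(2R,3R)-3-[(1S)-1,2-dihydroxyethyl]-4-methylidene-5-oxooxolan-2-yl}-2-iodohepta-2,6-dienoate
Conditions: 16, NIS, MeCN, −20 °C, 20 min; then 15, −20 °C to rt
Reagents that add atoms: N-iodosuccinimide, O=C1CCC(=O)N1I
Why: Wittig olefination with the α-iodo stabilised ylide (pre-formed from 16 and NIS so that no free NIS meets the alkenes) should give the Z α-iodoenoate with the ester trans to the chain, and the free diol is tolerated.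

Step 9
Reactants: 17 methyl (2Z,6E)-6-{[(tert-butyldiphenylsilyl)oxy]methyl}-7-{(2R,3R)-3-[(1S)-1,2-dihydroxyethyl]-4-methylidene-5-oxooxolan-2-yl}-2-iodohepta-2,6-dienoate
Product: 19 methyl (2Z,6E)-6-{[(tert-butyldiphenylsilyl)oxy]methyl}-2-iodo-7-{(2R,3S)-4-methylidene-3-[(1S)-1-(2-methylpropanoyloxy)-2-(triethylsilyloxy)ethyl]-5-oxooxolan-2-yl}hepta-2,6-dienoate, via primary triethylsilyl ether 18 (not isolated)
Conditions: TESCl (1.05 equiv), imidazole, CH2Cl2, −40 °C; then (i-PrCO)2O, DMAP (cat.), 0 °C to rt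
Reagents that add atoms: chlorotriethylsilane, CC[Si](Cl)(CC)CC; 2-methylpropanoic anhydride, CC(C)C(=O)OC(=O)C(C)C
Why: Kinetic silylation of the primary 9-hydroxyl followed in the same flask by DMAP-catalysed acylation of the remaining secondary 8-hydroxyl differentiates the diol without changing a stereocentre.

Step 10
Reactants: 19 methyl (2Z,6E)-6-{[(tert-butyldiphenylsilyl)oxy]methyl}-2-iodo-7-{(2R,3S)-4-methylidene-3-[(1S)-1-(2-methylpropanoyloxy)-2-(triethylsilyloxy)ethyl]-5-oxooxolan-2-yl}hepta-2,6-dienoate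
Product: 20 methyl (2Z,6E)-6-{[(tert-butyldiphenylsilyl)oxy]methyl}-2-iodo-7-{(2R,3S)-4-methylidene-3-[(1S)-1-(2-methylpropanoyloxy)-2-oxoethyl]-5-oxooxolan-2-yl}hepta-2,6-dienoate
Conditions: (COCl)2, DMSO, CH2Cl2, −78 to −40 °C; then Et3N, −78 to 0 °C
Reagents that add atoms: none
Why: Swern oxidation converts a primary triethylsilyl ether directly into the aldehyde, which avoids a free 9-hydroxyl next to the 8-ester (no acyl migration), and the low temperature limits epimerisation at C8.

Step 11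
Reactants: 20 methyl (2Z,6E)-6-{[(tert-butyldiphenylsilyl)oxy]methyl}-2-iodo-7-{(2R,3S)-4-methylidene-3-[(1S)-1-(2-methylpropanoyloxy)-2-oxoethyl]-5-oxooxolan-2-yl}hepta-2,6-dienoate
Product: 21 methyl (6R,7S,8S,9S)-15-(tert-butyldiphenylsilyloxy)-9-hydroxy-8-(2-methylpropanoyloxy)germacra-1(10)E,4E,11(13)-trien-12,6-olid-14-oate
Conditions: CrCl2 (8 equiv), chiral oxazoline–sulfonamide ligand (enantiomer chosen for Si-face delivery to C9=O), Et3N, NiCl2·2,9-dimethylphenanthroline (cat.), MeCN/THF, rt, 2 mM, slow addition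
Reagents that add atoms: none
Why: Nozaki–Hiyama–Kishi macrocyclisation adds the alkenylchromium formed from the α-iodoenoate to the C9 aldehyde, closing the ten-membered ring with the ring-cis C1=C10 geometry, and the 9S configuration (Si-face attack) is to be enforced by the chiral chromium complex against the Felkin bias of the α-acyloxy aldehyde.

Step 12
Reactants: 21 methyl (6R,7S,8S,9S)-15-(tert-butyldiphenylsilyloxy)-9-hydroxy-8-(2-methylpropanoyloxy)germacra-1(10)E,4E,11(13)-trien-12,6-olid-14-oate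
Product: 22 methyl (6R,7S,8S,9S)-9-acetoxy-15-(tert-butyldiphenylsilyloxy)-8-(2-methylpropanoyloxy)germacra-1(10)E,4E,11(13)-trien-12,6-olid-14-oate
Conditions: Ac2O, DMAP (cat.), pyridine, CH2Cl2, 0 °C
Reagents that add atoms: acetic anhydride, CC(=O)OC(C)=O
Why: DMAP-catalysed acetylation of the only free hydroxyl proceeds with retention at C9.

Step 13
Reactants: 22 methyl (6R,7S,8S,9S)-9-acetoxy-15-(tert-butyldiphenylsilyloxy)-8-(2-methylpropanoyloxy)germacra-1(10)E,4E,11(13)-trien-12,6-olid-14-oate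
Product: 23 methyl (6R,7S,8S,9S)-9-acetoxy-15-hydroxy-8-(2-methylpropanoyloxy)germacra-1(10)E,4E,11(13)-trien-12,6-olid-14-oate (CNP0242134.2)
Conditions: HF·pyridine, pyridine/THF, 0 °C to rt
Reagents that add atoms: none
Why: Fluoride-mediated desilylation cleaves the Si–O bond under buffered conditions that should leave the three esters, the lactone and the enoate untouched.

Compound list
1 | but-2-yne-1,4-diol | OCC#CCO | starting material
2 | 4-[(tert-butyldiphenylsilyl)oxy]but-2-yn-1-ol | OCC#CCO[Si](c1ccccc1)(c1ccccc1)C(C)(C)C | intermediate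
3 | sodium cyclic alkenylalanate of 2 (Al bonded to the carbinol oxygen and to the alkene carbon bearing CH2OTBDPS) | [Na+].COCCO[Al-]1(OCCOC)OCC=C1CO[Si](c1ccccc1)(c1ccccc1)C(C)(C)C | intermediate
4 | (2Z)-4-[(tert-butyldiphenylsilyl)oxy]-3-iodobut-2-en-1-ol | OC/C=C(\I)CO[Si](c1ccccc1)(c1ccccc1)C(C)(C)C | intermediate
5 | [2-(1,3-dioxolan-2-yl)ethyl]zinc bromide | Br[Zn]CCC1OCCO1 | starting material
6 | (2E)-3-{[(tert-butyldiphenylsilyl)oxy]methyl}-5-(1,3-dioxolan-2-yl)pent-2-en-1-ol | OC/C=C(/CO[Si](c1ccccc1)(c1ccccc1)C(C)(C)C)CCC1OCCO1 | intermediate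
7 | tert-butyl{[(2E)-4-bromo-2-[2-(1,3-dioxolan-2-yl)ethyl]but-2-en-1-yl]oxy}diphenylsilane | BrC/C=C(/CO[Si](c1ccccc1)(c1ccccc1)C(C)(C)C)CCC1OCCO1 | intermediate
8 | tributylphosphane | CCCCP(CCCC)CCCC | starting material
9 | (4R)-2,2-dimethyl-1,3-dioxolane-4-carbaldehyde | CC1(C)OC[C@H](C=O)O1 | starting material
10 | tributyl[(2E)-3-{[(tert-butyldiphenylsilyl)oxy]methyl}-5-(1,3-dioxolan-2-yl)pent-2-en-1-yl]phosphonium bromide | CCCC[P+](CCCC)(CCCC)C/C=C(/CO[Si](c1ccccc1)(c1ccccc1)C(C)(C)C)CCC1OCCO1.[Br-] | intermediate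
11 | allylic ylide from 10 | CCCCP(CCCC)(CCCC)=C/C=C(/CO[Si](c1ccccc1)(c1ccccc1)C(C)(C)C)CCC1OCCO1 | intermediate
12 | (4S)-4-[(1E,3E)-4-{[(tert-butyldiphenylsilyl)oxy]methyl}-6-(1,3-dioxolan-2-yl)hexa-1,3-dien-1-yl]-2,2-dimethyl-1,3-dioxolane | CC1(C)OC[C@H](/C=C/C=C(/CO[Si](c2ccccc2)(c2ccccc2)C(C)(C)C)CCC2OCCO2)O1 | intermediate
13 | 2-bromoprop-2-enoic acid | C=C(Br)C(=O)O | starting material
14 | (4S,5R)-5-[(1E)-2-{[(tert-butyldiphenylsilyl)oxy]methyl}-4-(1,3-dioxolan-2-yl)but-1-en-1-yl]-4-[(4S)-2,2-dimethyl-1,3-dioxolan-4-yl]-3-methylideneoxolan-2-one | C=C1C(=O)O[C@H](/C=C(/CO[Si](c2ccccc2)(c2ccccc2)C(C)(C)C)CCC2OCCO2)[C@H]1[C@H]1COC(C)(C)O1 | intermediate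
15 | (4E)-4-{[(tert-butyldiphenylsilyl)oxy]methyl}-5-{(2R,3R)-3-[(1S)-1,2-dihydroxyethyl]-4-methylidene-5-oxooxolan-2-yl}pent-4-enal | C=C1C(=O)O[C@H](/C=C(/CO[Si](c2ccccc2)(c2ccccc2)C(C)(C)C)CCC=O)[C@H]1[C@H](O)CO | intermediate
16 | methyl (triphenyl-λ5-phosphanylidene)acetate | COC(=O)C=P(c1ccccc1)(c1ccccc1)c1ccccc1 | starting material
17 | methyl (2Z,6E)-6-{[(tert-butyldiphenylsilyl)oxy]methyl}-7-{(2R,3R)-3-[(1S)-1,2-dihydroxyethyl]-4-methylidene-5-oxooxolan-2-yl}-2-iodohepta-2,6-dienoate | C=C1C(=O)O[C@H](/C=C(/CO[Si](c2ccccc2)(c2ccccc2)C(C)(C)C)CC/C=C(\I)C(=O)OC)[C@H]1[C@H](O)CO | intermediate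
18 | primary triethylsilyl ether of 17: (2R,3R)-oxolanyl ring with (1S)-1-hydroxy-2-(triethylsilyloxy)ethyl side chain | C=C1C(=O)O[C@H](/C=C(/CO[Si](c2ccccc2)(c2ccccc2)C(C)(C)C)CC/C=C(\I)C(=O)OC)[C@H]1[C@H](O)CO[Si](CC)(CC)CC | intermediate
19 | methyl (2Z,6E)-6-{[(tert-butyldiphenylsilyl)oxy]methyl}-2-iodo-7-{(2R,3S)-4-methylidene-3-[(1S)-1-(2-methylpropanoyloxy)-2-(triethylsilyloxy)ethyl]-5-oxooxolan-2-yl}hepta-2,6-dienoate | C=C1C(=O)O[C@H](/C=C(/CO[Si](c2ccccc2)(c2ccccc2)C(C)(C)C)CC/C=C(\I)C(=O)OC)[C@H]1[C@H](OC(=O)C(C)C)CO[Si](CC)(CC)CC | intermediate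
20 | methyl (2Z,6E)-6-{[(tert-butyldiphenylsilyl)oxy]methyl}-2-iodo-7-{(2R,3S)-4-methylidene-3-[(1S)-1-(2-methylpropanoyloxy)-2-oxoethyl]-5-oxooxolan-2-yl}hepta-2,6-dienoate | C=C1C(=O)O[C@H](/C=C(/CO[Si](c2ccccc2)(c2ccccc2)C(C)(C)C)CC/C=C(\I)C(=O)OC)[C@H]1[C@H](OC(=O)C(C)C)C=O | intermediate
21 | methyl (6R,7S,8S,9S)-15-(tert-butyldiphenylsilyloxy)-9-hydroxy-8-(2-methylpropanoyloxy)germacra-1(10)E,4E,11(13)-trien-12,6-olid-14-oate | C=C1C(=O)O[C@@H]2/C=C(/CO[Si](c3ccccc3)(c3ccccc3)C(C)(C)C)CC/C=C(/C(=O)OC)[C@H](O)[C@@H](OC(=O)C(C)C)[C@@H]12 | intermediate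
22 | methyl (6R,7S,8S,9S)-9-acetoxy-15-(tert-butyldiphenylsilyloxy)-8-(2-methylpropanoyloxy)germacra-1(10)E,4E,11(13)-trien-12,6-olid-14-oate | C=C1C(=O)O[C@@H]2/C=C(/CO[Si](c3ccccc3)(c3ccccc3)C(C)(C)C)CC/C=C(/C(=O)OC)[C@H](OC(C)=O)[C@@H](OC(=O)C(C)C)[C@@H]12 | intermediate
23 | methyl (6R,7S,8S,9S)-9-acetoxy-15-hydroxy-8-(2-methylpropanoyloxy)germacra-1(10)E,4E,11(13)-trien-12,6-olid-14-oate (CNP0242134.2) | C=C1C(=O)O[C@@H]2/C=C(/CO)CC/C=C(/C(=O)OC)[C@H](OC(C)=O)[C@@H](OC(=O)C(C)C)[C@@H]12 | target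

Total step count: 13. Longest linear sequence: 13 steps (from 1).

Steps most likely to fail

Step 6. The allylpalladium intermediate may lose a β-hydride from C7 instead of closing the lactone, the internal diene may insert slowly, or the facial selectivity at C7 (and hence the outcome at C6) may be poor. The fallback makes the same two bonds by radical-polar chemistry and sets out from 12. Diene 12 is treated with malonic acid and Mn(OAc)3·2H2O/KOAc in AcOH at 25–40 °C (oxidative free-radical lactone annulation: the malonyl radical adds to C7, the allyl radical is oxidised and the carboxylate closes on C6). This should give the α-carboxy lactone F1, which is converted by decarboxylative Mannich methylenation (aqueous CH2O, Et2NH, then gentle warming) into 14, where the route is rejoined.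

Step 11. Facial selectivity in the addition to the C9 aldehyde may be poor or reversed, because the substrate's own (polar Felkin) bias points to the 9R alcohol and the macrocyclic transition state is not predictable. The fallback sets out from 20 and fixes C9 by substitution instead of by facial control. Ligand-free CrCl2/NiCl2 cyclisation (DMSO/THF, high dilution) is run under substrate control to give the 9-epi alcohol F2. A Mitsunobu reaction (AcOH, PPh3, DIAD, toluene, 0 °C) then installs the acetate with inversion and returns to the route at 22.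

Step 5. E-selectivity of the ylide olefination may erode, or the α-alkoxy aldehyde 9 may epimerise under the basic ylide. The fallback sets out from 7. A Michaelis–Arbuzov reaction with P(OEt)3 (neat, 110 °C) gives the diethyl allylphosphonate F3, and a Horner–Wadsworth–Emmons reaction of its lithium carbanion (LiHMDS, THF, −78 °C) with 9 forms the E C6=C7 bond under the thermodynamic control typical of phosphonate carbanions, rejoining the route at 12.

Further compounds
F1 | step 6 | α-carboxy lactone: 14 with C11 bearing H and CO2H instead of the methylidene (same C6, C7, C8 configuration, C11 epimers) | OC(=O)C1C(=O)O[C@H](/C=C(/CO[Si](c2ccccc2)(c2ccccc2)C(C)(C)C)CCC2OCCO2)[C@H]1[C@H]1COC(C)(C)O1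
F2 | step 11 | 9-epi alcohol: methyl (6R,7S,8S,9R)-15-(tert-butyldiphenylsilyloxy)-9-hydroxy-8-(2-methylpropanoyloxy)germacra-1(10)E,4E,11(13)-trien-12,6-olid-14-oate | C=C1C(=O)O[C@@H]2/C=C(/CO[Si](c3ccccc3)(c3ccccc3)C(C)(C)C)CC/C=C(/C(=O)OC)[C@@H](O)[C@@H](OC(=O)C(C)C)[C@@H]12
F3 | step 5 | diethyl [(2E)-3-{[(tert-butyldiphenylsilyl)oxy]methyl}-5-(1,3-dioxolan-2-yl)pent-2-en-1-yl]phosphonate | CCOP(=O)(OCC)C/C=C(/CO[Si](c1ccccc1)(c1ccccc1)C(C)(C)C)CCC1OCCO1
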